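The numbers in the tables are calculated with made-up constants, and the scatter is random.

A mole of electrophile that reacts puts a mole of nucleophile into target and, if the acid it sets free is wholly bound, takes a second mole as protonated nucleophile.

| setting | south-west | north-east | flask |
|---|---|---|---|
| electrophile | 1 M | 0.67 M | 1.0 M |
| nucleophile | 1.8 M | 1.8 M | 1.80 M |
| remark | the very flask that is asked about, followed so far | run made earlier |  |
| time |  |  | 3.0 min |

| run | time / s | electrophile / % | target / % |
|---|---|---|---|
| south-west | 25.0 | 43.4 | 53.6 |
| south-west | 50.0 | 28.6 | 68.8 |
| south-west | 60.0 | 24.9 | 71.8 |
| south-west | 90.0 | 18.3 | 78.4 |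
| north-east | 10.0 | 63.1 | 35.5 |
| north-east | 12.0 | 58.1 | 39.8 |
| north-east | 30.0 | 33.5 | 63.6 |
| north-east | 80.0 | 10.3 | 84.0 |

(readings scatter by 0.5 percentage points)

- the numbers in the tables scatter with a standard deviation of 0.5 percentage points
- a reading or a percentage of target counts all its forms, free or not
- the earlier runs do not show how much of nucleophile is bound; that part of a forecast is a guess

- part of the electrophile that has reacted at 3.0 min
- share of the unused nucleophile that is free and not bound as protonated nucleophile, at 3.0 min

I need the free nucleophile late in the south-west run, the flask asked about, and I can reach it two ways. Between 60.0 s and 90.0 s, on average 0.784 M of electrophile has reacted, so the balance with full binding leaves 0.232 M free.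

The second way uses rates. In the north-east run up to 10.0 s, free nucleophile averages 1.55 M. Treating the decay as pseudo-first-order gives a rate constant of 0.0297 M⁻¹ s⁻¹. The south-west electrophile decays at 0.0103 s⁻¹, which implies 0.346 M free.

The two part by 0.114 M. The balance is the one that cheats, because it assumes that no acid stays unbound at this late point. The rate way carries the same assumption, but through its constant, read early in the north-east run. With no binding at all in that stretch, free nucleophile there averages 1.68 M, and the south-west free amount becomes 0.374 M, larger than before, so the gap does not come from that assumption. Each unbound acid spares one nucleophile, so I read this gap as the unbound acid itself. Bound nucleophile is then 0.670 M, and the binding constant, bound amount over free nucleophile times unbound acid, reads 16.9 M⁻¹.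

The forecast gives 90% reacted and 21% free, and adds: “The fr value rests on an inferred K, so it is soft.” At that conversion, my constant binds 0.697 M of the unused nucleophile, which leaves 22.5% free. That differs a little from the forecast, though both come from the same readings.

The flask gives 90.5% reacted and 23.3% free.

    crystals ⇌ target, rate k1*(cs1 - [target]) while solid is left; crystals form when [target] > cs1 (solubility = 42.0 mM, k = 1.20 s⁻¹)
    electrophile + nucleophile → acid set free + target (k = 0.0300 M⁻¹ s⁻¹)
    target ⇌ isomer of the product (K = 0.350, k = 0.0150 s⁻¹)
    nucleophile + target → over-reaction product (k = 0.00570 M⁻¹ s⁻¹)
    nucleophile + acid set free ⇌ protonated nucleophile, settled at all times (K = 14.0 M⁻¹)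

The neighbouring flask, charged with 0.45 M of nucleophile, reaches 34.7% reacted, past the 22.5% that full binding would allow. The same constant, applied to that flask's conversion and balance, binds 0.0840 M and leaves 18.3% of its unused nucleophile free. That neighbouring flask gives 21.0%.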